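The C5–C10 bond, which joins the methyl-bearing quaternary C10 to the β-carbon C5 of a C3-keto C4=C5 enone, is shared by rings A and B, so both rings are cut from one ten-membered carbocycle (C1–C10). Hydrogen-atom transfer to the C10 exocyclic methylene (the future C20 methyl) gives a tertiary radical that adds across the ring to C5, forging the trans-decalin, the quaternary centre and the C5 and C4 stereocentres in one operation. The precursor is an E-cyclodec-2-enone carrying the C10 methylene, a C8 silyl ether trans to the C9 side chain, and C13 masked as a dioxolane; C9, set by an Evans aldol, is its controlling stereocentre.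

Key step: step 14

Remarks on the chemistry (one line each):
- Labdane numbering is used throughout; the target is read as an ent-labdane with C20 and the C9 chain cis, H5 trans to C20, the C3 oxygen and C18 equatorial and the C4 methyl axial.
- Precursor 22 and product 23 carry the same spatial arrangement at C9 as the target (checked centre by centre); no correction of the skeleton was needed.
- C8 is carried as a silyl ether trans to the C9 chain rather than as a ketal: it comes directly from the aldol that sets C9, so no epimerisable β,γ-unsaturated C8 ketone is made before ring closure, and both groups are pseudo-equatorial in the chair–chair arrangement.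
- The side chain already holds C16 and C13 (as a dioxolane): it offers no weak C–H bond to the C10 radical and needs no later oxidation or methyl addition.
- C4 is functionalised through the C1=C2 enone 25, whose only acidic position is C4; direct enolisation of a trans-fused 4-methyl-3-decalone toward C4 is assumed unreliable.
- Compounds 1, 5, 8, 15, 35 and 39 are taken as commercial.

Step 1
Reactants: 1 hex-4-yn-1-ol
Product: 3 (E)-5-iodohex-4-en-1-ol, via alkenylzirconocene 2 (not isolated)
Conditions: Cp2Zr(H)Cl (2.5 equiv), THF, rt to 40 °C; then I2, 0 °C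
Reagents that add atoms: iodine, II
Why: Syn hydrozirconation of the 2-alkyne with excess Cp2Zr(H)Cl equilibrates zirconium to the methyl-bearing carbon, and iodinolysis with retention should give the E-configured 2-iodoalkene (hydrozirconation–iodination).

Step 2
Reactants: 3 (E)-5-iodohex-4-en-1-ol
Product: 4 (E)-5-iodohex-4-enal
Conditions: Dess–Martin periodinane, NaHCO3, CH2Cl2, 0 °C to rt
Reagents that add atoms: none
Why: Dess–Martin oxidation of a primary alcohol stops at the aldehyde and leaves the alkenyl iodide untouched.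

Step 3
Reactants: 5 5-oxohexanoic acid
Product: 7 4-(2-methyl-1,3-dioxolan-2-yl)butanoic acid, via hydroxyethyl ester 6 (not isolated)
Conditions: ethylene glycol, TsOH·H2O (cat.), toluene, reflux, Dean–Stark; then NaOH, MeOH/H2O, rt; then NaH2PO4 to pH 5
Reagents that add atoms: ethylene glycol, OCCO; sodium hydroxide, [Na+].[OH-]
Why: Acid-catalysed ketalisation with azeotropic removal of water (the acid is esterified at the same time) followed by saponification returns the acid while the base-stable dioxolane stays.

Step 4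
Reactants: 7 4-(2-methyl-1,3-dioxolan-2-yl)butanoic acid; 8 (R)-4-benzyl-1,3-oxazolidin-2-one
Product: 10 (R)-4-benzyl-3-[4-(2-methyl-1,3-dioxolan-2-yl)butanoyl]-1,3-oxazolidin-2-one, via mixed pivalic anhydride 9 (not isolated)
Conditions: PivCl, Et3N, THF, −20 °C; then 8, LiCl, −20 °C to rt
Reagents that add atoms: none
Why: N-acylation of the oxazolidinone at the less hindered carbonyl of a mixed pivalic anhydride is the standard way to Evans imides.

Step 5
Reactants: 10 imide; 4 (E)-5-iodohex-4-enal
Product: 12 (R)-4-benzyl-3-[(2R,3S,6E)-3-hydroxy-7-iodo-2-[2-(2-methyl-1,3-dioxolan-2-yl)ethyl]oct-6-enoyl]-1,3-oxazolidin-2-one, via dibutylboron enolate 11 (not isolated)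
Conditions: Bu2BOTf, iPr2NEt, CH2Cl2, −78 to 0 °C; then 4, −78 to 0 °C; then pH 7 buffer, MeOH, H2O2
Reagents that add atoms: none
Why: Evans syn-aldol reaction, in which the Z-boron enolate reacts through a Zimmerman–Traxler chair on the face away from the benzyl group, which sets C9 (R in the imide) and C8 (S) in a syn relation.

Step 6
Reactants: 12 syn-aldol imide
Product: 13 (2R,3S,6E)-3-hydroxy-7-iodo-N-methoxy-N-methyl-2-[2-(2-methyl-1,3-dioxolan-2-yl)ethyl]oct-6-enamide
Conditions: MeNH(OMe)·HCl, AlMe3, CH2Cl2, −10 to 0 °C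
Reagents that add atoms: N,O-dimethylhydroxylamine hydrochloride, CNOC.Cl
Why: The aluminium amide formed from AlMe3 and the amine salt opens the exocyclic imide carbonyl of the β-hydroxy imide without touching C9, and auxiliary 8 is recovered (Weinreb transamidation).

Step 7
Reactants: 13 hydroxy Weinreb amide
Product: 14 (2R,3S,6E)-3-[(tert-butyldimethylsilyl)oxy]-7-iodo-N-methoxy-N-methyl-2-[2-(2-methyl-1,3-dioxolan-2-yl)ethyl]oct-6-enamide
Conditions: TBSOTf, 2,6-lutidine, CH2Cl2, −78 °C
Reagents that add atoms: tert-butyldimethylsilyl triflate, CC(C)(C)[Si](C)(C)OS(=O)(=O)C(F)(F)F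
Why: Silylation of the secondary C8 hydroxyl with a silyl triflate and a hindered base is fast at low temperature, where the ketal is inert.

Step 8
Reactants: 14 silylated Weinreb amide; 15 (3-bromopropoxy)(tert-butyl)dimethylsilane
Product: 17 (5R,6S,9E)-1,6-bis[(tert-butyldimethylsilyl)oxy]-10-iodo-5-[2-(2-methyl-1,3-dioxolan-2-yl)ethyl]undec-9-en-4-one, via Grignard reagent 16 (not isolated)
Conditions: 15, Mg, THF, rt; then 14, THF, 0 °C to rt; sat. aq NH4Cl
Reagents that add atoms: none
Why: The Grignard reagent adds only once because the chelated tetrahedral intermediate survives until work-up, so the C10 ketone should form without over-addition or loss of configuration at C9 (Weinreb ketone synthesis).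

Step 9
Reactants: 17 C10 ketone
Product: 18 (5S,6S,9E)-1,6-bis[(tert-butyldimethylsilyl)oxy]-10-iodo-4-methylidene-5-[2-(2-methyl-1,3-dioxolan-2-yl)ethyl]undec-9-ene
Conditions: Cp2TiMe2, toluene/THF, 65 °C, dark
Reagents that add atoms: dimethyltitanocene Cp2TiMe2, C[Ti](C)(C1C=CC=C1)C1C=CC=C1
Why: The non-basic titanium methylidene released from Cp2TiMe2 methylenates the hindered, enolisable ketone without epimerising C9 or eliminating the β-silyloxy group (Petasis olefination).

Step 10
Reactants: 18 bis-silyl ether
Product: 19 (5S,6S,9E)-6-[(tert-butyldimethylsilyl)oxy]-10-iodo-4-methylidene-5-[2-(2-methyl-1,3-dioxolan-2-yl)ethyl]undec-9-en-1-ol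
Conditions: HF·pyridine, pyridine, THF, 0 °C
Reagents that add atoms: none
Why: Buffered HF·pyridine cleaves the unhindered primary silyl ether much faster than the secondary C8 silyl ether next to the branched C9 (selective desilylation).

Step 11
Reactants: 19 primary alcohol
Product: 20 (5S,6S,9E)-6-[(tert-butyldimethylsilyl)oxy]-10-iodo-4-methylidene-5-[2-(2-methyl-1,3-dioxolan-2-yl)ethyl]undec-9-enal
Conditions: Dess–Martin periodinane, NaHCO3, CH2Cl2, 0 °C to rt
Reagents that add atoms: none
Why: Buffered Dess–Martin oxidation gives the C3 aldehyde under conditions that leave ketal, silyl ether and alkenyl iodide intact.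

Step 12
Reactants: 20 iodo aldehyde
Product: 21 (2E,6S,7S)-6-[(tert-butyldimethylsilyl)oxy]-2-methyl-8-methylidene-7-[2-(2-methyl-1,3-dioxolan-2-yl)ethyl]cyclodec-2-en-1-ol (C3 epimers)
Conditions: CrCl2 (8 equiv), NiCl2 (2 mol%), DMSO, 0.005 M, rt
Reagents that add atoms: none
Why: In this intramolecular Nozaki–Hiyama–Kishi reaction nickel inserts into the C4–I bond, transmetallation gives an alkenyl species of trivalent chromium that adds only to the aldehyde with retention of the E geometry, and high dilution favours ring closure; the C3 carbinol configuration does not matter because it is oxidised next.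

Step 13
Reactants: 21 cyclic allylic alcohol
Product: 22 (2E,6S,7S)-6-[(tert-butyldimethylsilyl)oxy]-2-methyl-8-methylidene-7-[2-(2-methyl-1,3-dioxolan-2-yl)ethyl]cyclodec-2-en-1-one
Conditions: Dess–Martin periodinane, NaHCO3, CH2Cl2, 0 °C, dark
Reagents that add atoms: none
Why: Mild, buffered oxidation of the allylic alcohol gives the E-enone without acid or base that could isomerise the strained E-alkene or move the exocyclic double bond.

Step 14
Reactants: 22 E-cyclodecenone precursor
Product: 23 trans-decal-3-one with equatorial 4-methyl and 8-silyloxy groups (full structure in the list)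
Conditions: Fe(acac)3 (0.3 equiv), PhSiH3 (2.5 equiv), EtOH/(CH2OH)2 (5:1), 0.01 M, 60 °C
Reagents that add atoms: none
Why: Proposed new method: Fe(acac)3 and PhSiH3 generate an iron hydride in ethanol that hands a hydrogen atom to C20 of the electron-rich methylene (Markovnikov), so the unpaired electron sits on tertiary C10; this nucleophilic radical attacks the β-carbon C5 of the enone across the ring, and divalent iron reduces the resulting C4 α-keto radical to an enolate that ethanol protonates. The closest known chemistry is the Fe(acac)3/PhSiH3 reductive coupling of alkenes with enones by hydrogen-atom transfer (including its intramolecular Giese variant), together with transannular radical and cationic closures of cyclodeca-1,5-dienes to decalins; their combination on a cyclodecenone is new. The one new bond closes ring B in the 6-exo mode (tether C9–C8–C7–C6) and ring A in the 6-endo mode (tether C1–C2–C3, with C4 inside the ring). C10 and C5 are set by a chair–chair transition state in which the C9 side chain and the trans C8 silyloxy group are both pseudo-equatorial, which puts the new C20 methyl axial and cis to C11 and H5 on the opposite face (trans fusion); C4 is set by protonation and should equilibrate to the equatorial methyl epimer, and either epimer serves steps 15 and 16. The step needs hydrogen-atom transfer to the 1,1-disubstituted alkene and not to the enone, and ring closure faster than reduction of the C10 radical or a 1,5-hydrogen shift from allylic C6; the electron-poor enone, the polarity match, the proximity of C10 and C5 inside the ring, high dilution and the absence of a weak C–H bond on the side chain (C13 is a ketal carbon) should secure this.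

Step 15
Reactants: 23 trans-decal-3-one
Product: 25 C1=C2 enone (decal-1-en-3-one), via silyl enol ether 24 (not isolated)
Conditions: LiN(iPr)2, TMSCl, THF, −78 °C; then Pd(OAc)2, MeCN, rt
Reagents that add atoms: none
Why: Kinetic deprotonation occurs at the C2 methylene and not at the hindered tertiary C4–H, and Saegusa–Ito oxidation of the C2=C3 silyl enol ether installs the C1=C2 double bond, after which C4 is the only enolisable position.

Step 16
Reactants: 25 C1=C2 enone
Product: 27 4-hydroxymethyl enone, via lithium dienolate 26 (not isolated)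
Conditions: LiN(iPr)2, THF, −78 °C; then CH2O (gas from cracked paraformaldehyde), −78 to −40 °C; AcOH
Reagents that add atoms: formaldehyde, C=O
Why: α′-Deprotonation gives the cross-conjugated dienolate regiospecifically (C10 is quaternary, so no γ-proton exists), and its aldol reaction with monomeric formaldehyde should take place on the face opposite the axial C20 methyl, which makes C4 quaternary with the hydroxymethyl group equatorial and trans to C20.

Step 17
Reactants: 27 4-hydroxymethyl enone
Product: 29 3,18-diol, via saturated hydroxy ketone 28 (not isolated)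
Conditions: H2 (1 atm), Pd/C, EtOAc, rt; filter; then NaBH4, EtOH, 0 °C
Reagents that add atoms: none
Why: Catalytic hydrogenation saturates the only C=C bond, and NaBH4 then delivers hydride to C3 along the axial trajectory on the face away from the axial C4 methyl, which should give the equatorial C3 alcohol.

Step 18
Reactants: 29 3,18-diol
Product: 30 3,18-acetonide
Conditions: 2,2-dimethoxypropane, PPTS (cat.), CH2Cl2, rt
Reagents that add atoms: 2,2-dimethoxypropane, COC(C)(C)OC
Why: Acid-catalysed transacetalisation closes the six-membered isopropylidene acetal across the C3 and C18 hydroxyls under anhydrous conditions that do not hydrolyse the side-chain dioxolane.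

Step 19
Reactants: 30 3,18-acetonide
Product: 31 C8 alcohol
Conditions: Bu4NF, THF, rt to 45 °C
Reagents that add atoms: none
Why: Fluoride cleaves the Si–O bond of the remaining silyl ether, while both acetals are stable to the basic medium.

Step 20
Reactants: 31 C8 alcohol
Product: 32 C8 ketone
Conditions: Dess–Martin periodinane, NaHCO3, CH2Cl2, rt
Reagents that add atoms: none
Why: Oxidation of the only free hydroxyl gives the C8 ketone, and C9 keeps its equatorial side chain because that is also the thermodynamically preferred epimer.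

Step 21
Reactants: 32 C8 ketone
Product: 33 8(17)-alkene acetonide
Conditions: Ph3PCH3Br, KOtBu, toluene, rt; then 32, 60 °C
Reagents that add atoms: methylenetriphenylphosphorane (made in the flask from methyltriphenylphosphonium bromide and KOtBu), C=P(c1ccccc1)(c1ccccc1)c1ccccc1
Why: Wittig methylenation of the hindered C8 ketone is the established entry to the labdane 8(17)-alkene, and no ester or other carbonyl group is present to compete.

Step 22
Reactants: 33 8(17)-alkene acetonide
Product: 34 3,18-dihydroxy-8(17)-en-13-one (methyl ketone diol)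
Conditions: AcOH/THF/H2O (3:1:1), 45 °C
Reagents that add atoms: water, O
Why: Mild aqueous acid hydrolyses the isopropylidene acetal and the dioxolane together but is too weak to shift the exocyclic C8=C17 double bond.

Step 23
Reactants: 34 methyl ketone diol; 35 allyl diethylphosphonoacetate
Product: 37 allyl 3,18-dihydroxy-ent-labda-8(17),13E-dien-15-oate, via sodium phosphonate 36 (not isolated)
Conditions: 35, NaH, THF, 0 °C; then 34, rt to 50 °C
Reagents that add atoms: none
Why: Horner–Wadsworth–Emmons olefination of the methyl ketone with the stabilised phosphonate anion, which is too weakly basic to disturb the free hydroxyls, should give the trisubstituted enoate with the E isomer predominating; the minor Z isomer is removed by chromatography.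

Step 24
Reactants: 37 dihydroxy allyl ester
Product: 38 allyl 18-[(tert-butyldimethylsilyl)oxy]-3-hydroxy-ent-labda-8(17),13E-dien-15-oate
Conditions: TBSCl, imidazole, CH2Cl2, 0 °C
Reagents that add atoms: tert-butyldimethylsilyl chloride, CC(C)(C)[Si](C)(C)Cl
Why: The primary C18 hydroxyl is silylated far faster than the secondary C3 hydroxyl next to quaternary C4, which leaves C3–OH free for acylation.

Step 25
Reactants: 38 C18 silyl ether; 39 angelic acid
Product: 41 allyl 3-angeloyloxy-18-[(tert-butyldimethylsilyl)oxy]-ent-labda-8(17),13E-dien-15-oate, via mixed anhydride 40 (not isolated)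
Conditions: 39, 2,4,6-trichlorobenzoyl chloride, Et3N, toluene, rt; then 38, 80 °C
Reagents that add atoms: none
Why: Acylation of the hindered C3 hydroxyl by the preformed mixed 2,4,6-trichlorobenzoic anhydride without a nucleophilic catalyst (Yamaguchi-type esterification) should transfer the angeloyl group with its Z geometry intact, because no reversible conjugate addition to the acyl donor takes place.

Step 26
Reactants: 41 allyl ester
Product: 42 3-angeloyloxy-18-[(tert-butyldimethylsilyl)oxy]-ent-labda-8(17),13E-dien-15-oic acid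
Conditions: Pd(PPh3)4 (5 mol%), morpholine, THF, rt
Reagents that add atoms: none
Why: Zerovalent palladium ionises the allyl ester to a π-allyl complex that morpholine traps, which frees the acid under neutral conditions that leave the angelate, the silyl ether and the alkenes untouched (Tsuji–Trost deallylation).

Step 27
Reactants: 42 silyl-protected acid
Product: 43 CNP0420226.2
Conditions: HF·pyridine, THF, 0 °C to rt
Reagents that add atoms: none
Why: Mildly acidic fluoride removes the primary silyl ether without the basic conditions that could move the angeloyl group from O3 to O18 or isomerise it to the tiglate.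

Compound list

1 | hex-4-yn-1-ol | CC#CCCCO | starting material
2 | (E)-alkenylzirconocene chloride (Zr on the methyl-bearing carbon; hydroxyl bound as zirconocene alkoxide) | C/C(=C\CCCO[Zr](Cl)(C1C=CC=C1)C1C=CC=C1)[Zr](Cl)(C1C=CC=C1)C1C=CC=C1 | intermediate
3 | (E)-5-iodohex-4-en-1-ol | C/C(I)=C\CCCO | intermediate
4 | (E)-5-iodohex-4-enal | C/C(I)=C\CCC=O | intermediate
5 | 5-oxohexanoic acid | CC(=O)CCCC(=O)O | starting material
6 | 2-hydroxyethyl 4-(2-methyl-1,3-dioxolan-2-yl)butanoate | CC1(CCCC(=O)OCCO)OCCO1 | intermediate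
7 | 4-(2-methyl-1,3-dioxolan-2-yl)butanoic acid | CC1(CCCC(=O)O)OCCO1 | intermediate
8 | (R)-4-benzyl-1,3-oxazolidin-2-one | O=C1N[C@H](Cc2ccccc2)CO1 | starting material
9 | mixed anhydride of 7 with pivalic acid | CC1(CCCC(=O)OC(=O)C(C)(C)C)OCCO1 | intermediate
10 | (R)-4-benzyl-3-[4-(2-methyl-1,3-dioxolan-2-yl)butanoyl]-1,3-oxazolidin-2-one | CC1(CCCC(=O)N2[C@H](Cc3ccccc3)COC2=O)OCCO1 | intermediate
11 | dibutylboron (Z)-enolate of 10 | CCCCB(CCCC)O/C(=C\CCC1(C)OCCO1)N1[C@H](Cc2ccccc2)COC1=O | intermediate
12 | (R)-4-benzyl-3-[(2R,3S,6E)-3-hydroxy-7-iodo-2-[2-(2-methyl-1,3-dioxolan-2-yl)ethyl]oct-6-enoyl]-1,3-oxazolidin-2-one (syn aldol; labdane C9 R, C8 S) | O=C(N1[C@H](Cc2ccccc2)COC1=O)[C@H](CCC3(C)OCCO3)[C@@H](O)CC/C=C(\C)I | intermediate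
13 | (2R,3S,6E)-3-hydroxy-7-iodo-N-methoxy-N-methyl-2-[2-(2-methyl-1,3-dioxolan-2-yl)ethyl]oct-6-enamide | CON(C)C(=O)[C@H](CCC1(C)OCCO1)[C@@H](O)CC/C=C(\C)I | intermediate
14 | (2R,3S,6E)-3-[(tert-butyldimethylsilyl)oxy]-7-iodo-N-methoxy-N-methyl-2-[2-(2-methyl-1,3-dioxolan-2-yl)ethyl]oct-6-enamide | CON(C)C(=O)[C@H](CCC1(C)OCCO1)[C@@H](O[Si](C)(C)C(C)(C)C)CC/C=C(\C)I | intermediate
15 | (3-bromopropoxy)(tert-butyl)dimethylsilane | CC(C)(C)[Si](C)(C)OCCCBr | starting material
16 | 3-[(tert-butyldimethylsilyl)oxy]propylmagnesium bromide | CC(C)(C)[Si](C)(C)OCCC[Mg]Br | intermediate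
17 | (5R,6S,9E)-1,6-bis[(tert-butyldimethylsilyl)oxy]-10-iodo-5-[2-(2-methyl-1,3-dioxolan-2-yl)ethyl]undec-9-en-4-one | CC(C)(C)[Si](C)(C)OCCCC(=O)[C@H](CCC1(C)OCCO1)[C@@H](O[Si](C)(C)C(C)(C)C)CC/C=C(\C)I | intermediate
18 | (5S,6S,9E)-1,6-bis[(tert-butyldimethylsilyl)oxy]-10-iodo-4-methylidene-5-[2-(2-methyl-1,3-dioxolan-2-yl)ethyl]undec-9-ene | CC(C)(C)[Si](C)(C)OCCCC(=C)[C@H](CCC1(C)OCCO1)[C@@H](O[Si](C)(C)C(C)(C)C)CC/C=C(\C)I | intermediate
19 | (5S,6S,9E)-6-[(tert-butyldimethylsilyl)oxy]-10-iodo-4-methylidene-5-[2-(2-methyl-1,3-dioxolan-2-yl)ethyl]undec-9-en-1-ol | OCCCC(=C)[C@H](CCC1(C)OCCO1)[C@@H](O[Si](C)(C)C(C)(C)C)CC/C=C(\C)I | intermediate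
20 | (5S,6S,9E)-6-[(tert-butyldimethylsilyl)oxy]-10-iodo-4-methylidene-5-[2-(2-methyl-1,3-dioxolan-2-yl)ethyl]undec-9-enal | O=CCCC(=C)[C@H](CCC1(C)OCCO1)[C@@H](O[Si](C)(C)C(C)(C)C)CC/C=C(\C)I | intermediate
21 | (2E,6S,7S)-6-[(tert-butyldimethylsilyl)oxy]-2-methyl-8-methylidene-7-[2-(2-methyl-1,3-dioxolan-2-yl)ethyl]cyclodec-2-en-1-ol (both carbinol epimers) | C=C1CCC(O)/C(C)=C/CC[C@H](O[Si](C)(C)C(C)(C)C)[C@H]1CCC2(C)OCCO2 | intermediate
22 | (2E,6S,7S)-6-[(tert-butyldimethylsilyl)oxy]-2-methyl-8-methylidene-7-[2-(2-methyl-1,3-dioxolan-2-yl)ethyl]cyclodec-2-en-1-one (key-step precursor: C3 ketone, E C4=C5, C10 methylene, 8S, 9S) | C=C1CCC(=O)/C(C)=C/CC[C@H](O[Si](C)(C)C(C)(C)C)[C@H]1CCC2(C)OCCO2 | intermediate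
23 | trans-decal-3-one (key-step product): 4-methyl equatorial, 10-methyl axial and cis to the C9 chain, H5 trans to C20, (8S) OTBS and C9 2-(2-methyl-1,3-dioxolan-2-yl)ethyl chain both equatorial | CC(C)(C)[Si](C)(C)O[C@H]1CC[C@H]2[C@@](C)(CCC(=O)[C@@H]2C)[C@@H]1CCC3(C)OCCO3 | intermediate
24 | C2=C3 trimethylsilyl enol ether of 23 | CC(C)(C)[Si](C)(C)O[C@H]1CC[C@H]2[C@@](C)(CC=C(O[Si](C)(C)C)[C@@H]2C)[C@@H]1CCC3(C)OCCO3 | intermediate
25 | C1=C2 enone (decal-1-en-3-one) of 23 | CC(C)(C)[Si](C)(C)O[C@H]1CC[C@H]2[C@@](C)(C=CC(=O)[C@@H]2C)[C@@H]1CCC3(C)OCCO3 | intermediate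
26 | lithium C3=C4 dienolate of 25 | CC(C)(C)[Si](C)(C)O[C@H]1CC[C@H]2[C@@](C)(C=CC(O[Li])=C2C)[C@@H]1CCC3(C)OCCO3 | intermediate
27 | 4-hydroxymethyl-4-methyl enone (CH2OH equatorial, trans to C20) | CC(C)(C)[Si](C)(C)O[C@H]1CC[C@H]2[C@@](C)(C=CC(=O)[C@]2(C)CO)[C@@H]1CCC3(C)OCCO3 | intermediate
28 | saturated 18-hydroxy-3-ketone | CC(C)(C)[Si](C)(C)O[C@H]1CC[C@H]2[C@@](C)(CCC(=O)[C@]2(C)CO)[C@@H]1CCC3(C)OCCO3 | intermediate
29 | 3,18-diol (C3 hydroxyl equatorial) | CC(C)(C)[Si](C)(C)O[C@H]1CC[C@H]2[C@@](C)(CC[C@@H](O)[C@]2(C)CO)[C@@H]1CCC3(C)OCCO3 | intermediate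
30 | 3,18-O-isopropylidene acetal of 29 | CC(C)(C)[Si](C)(C)O[C@H]1CC[C@H]2[C@@](C)(CC[C@H]4OC(C)(C)OC[C@]24C)[C@@H]1CCC3(C)OCCO3 | intermediate
31 | C8 alcohol (acetonide, side-chain dioxolane) | O[C@H]1CC[C@H]2[C@@](C)(CC[C@H]4OC(C)(C)OC[C@]24C)[C@@H]1CCC3(C)OCCO3 | intermediate
32 | C8 ketone (acetonide, side-chain dioxolane) | O=C1CC[C@H]2[C@@](C)(CC[C@H]4OC(C)(C)OC[C@]24C)[C@@H]1CCC3(C)OCCO3 | intermediate
33 | 8(17)-alkene (acetonide, side-chain dioxolane) | C=C1CC[C@H]2[C@@](C)(CC[C@H]4OC(C)(C)OC[C@]24C)[C@@H]1CCC3(C)OCCO3 | intermediate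
34 | 3,18-dihydroxy-14,15-dinor-ent-labd-8(17)-en-13-one | C=C1CC[C@H]2[C@@](C)(CC[C@@H](O)[C@]2(C)CO)[C@@H]1CCC(C)=O | intermediate
35 | allyl diethylphosphonoacetate | CCOP(=O)(OCC)CC(=O)OCC=C | starting material
36 | sodium salt of 35 | [Na+].CCOP(=O)(OCC)[CH-]C(=O)OCC=C | intermediate
37 | allyl 3,18-dihydroxy-ent-labda-8(17),13E-dien-15-oate | C=C1CC[C@H]2[C@@](C)(CC[C@@H](O)[C@]2(C)CO)[C@@H]1CC/C(C)=C/C(=O)OCC=C | intermediate
38 | allyl 18-[(tert-butyldimethylsilyl)oxy]-3-hydroxy-ent-labda-8(17),13E-dien-15-oate | C=C1CC[C@H]2[C@@](C)(CC[C@@H](O)[C@]2(C)CO[Si](C)(C)C(C)(C)C)[C@@H]1CC/C(C)=C/C(=O)OCC=C | intermediate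
39 | angelic acid, (Z)-2-methylbut-2-enoic acid | C/C=C(/C)C(=O)O | starting material
40 | angelic 2,4,6-trichlorobenzoic anhydride | C/C=C(/C)C(=O)OC(=O)c1c(Cl)cc(Cl)cc1Cl | intermediate
41 | allyl 3-angeloyloxy-18-[(tert-butyldimethylsilyl)oxy]-ent-labda-8(17),13E-dien-15-oate | C=C1CC[C@H]2[C@@](C)(CC[C@@H](OC(=O)/C(C)=C\C)[C@]2(C)CO[Si](C)(C)C(C)(C)C)[C@@H]1CC/C(C)=C/C(=O)OCC=C | intermediate
42 | 3-angeloyloxy-18-[(tert-butyldimethylsilyl)oxy]-ent-labda-8(17),13E-dien-15-oic acid | C=C1CC[C@H]2[C@@](C)(CC[C@@H](OC(=O)/C(C)=C\C)[C@]2(C)CO[Si](C)(C)C(C)(C)C)[C@@H]1CC/C(C)=C/C(=O)O | intermediate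
43 | CNP0420226.2, 3-angeloyloxy-18-hydroxy-ent-labda-8(17),13E-dien-15-oic acid | C=C1CC[C@H]2[C@@](C)(CC[C@@H](OC(=O)/C(C)=C\C)[C@]2(C)CO)[C@@H]1CC/C(C)=C/C(=O)O | target

Total step count: 27 steps (telescoped operations counted as one step each).
Longest linear sequence: 25 steps (steps 1–2 and 5–27; the branch through steps 3–4 is equally long).

Steps most likely to fail

Step 14 (transannular radical conjugate addition). The iron hydride may reduce the C10 radical, or transfer hydrogen to the enone, before the C5–C10 bond forms. The fallback sets out from 22 and comes back at 23, and generates the same radical without any metal hydride. mCPBA with NaHCO3 in CH2Cl2 at 0 °C should epoxidise only the electron-rich exocyclic alkene to the spiro-epoxide F1 (both C10 epimers). Cp2TiCl, made from Cp2TiCl2 and Zn dust in THF at rt, then opens the epoxide homolytically at the more substituted carbon (Nugent–RajanBabu reaction). This gives the tertiary C10 radical, now carrying C20 as a titanium alkoxide, which closes across the ring onto C5; this type of closure is documented for 1(10)-epoxygermacranes going to eudesmanes. Protonation of the titanium enolate on work-up gives the C20-hydroxy decalone F2. Phenyl chlorothionoformate and pyridine convert it into the thionocarbonate F3, and Bu3SnH/AIBN in toluene at 110 °C (Barton–McCombie deoxygenation) reduces C20 to the methyl group of 23.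

Step 12 (ten-membered ring closure). Intermolecular coupling and loss of iodide by protonation may outrun closure of the strained ring. The fallback sets out from 14 and comes back at 21; it makes the C3–C4 bond between two molecules and closes the ring at C1–C2 by metathesis. Intermolecular CrCl2/NiCl2 coupling of 14 with acrolein gives the divinyl carbinol F4. Et3SiCl and imidazole give its triethylsilyl ether F5. Vinylmagnesium bromide converts the Weinreb amide into the vinyl ketone F6. Ring-closing metathesis (second-generation Hoveyda–Grubbs catalyst, toluene, 0.002 M, 80 °C) gives the ten-membered C10 enone F7. Conjugate reduction with [(Ph3P)CuH]6 gives the saturated C10 ketone F8, and Cp2TiMe2 gives the C10 methylene compound F9. HF·pyridine/pyridine at 0 °C removes the triethylsilyl group and returns 21.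

Step 25 (angeloylation). Slow acylation of the hindered C3 hydroxyl may give the Z acyl donor time to isomerise to the E (tiglate) form. The fallback sets out from 38 and comes back at 41; it builds the Z double bond on the molecule. Esterification of 38 with 2-[bis(2,2,2-trifluoroethoxy)phosphoryl]propanoic acid (DCC, DMAP, CH2Cl2) gives the phosphonopropionate F10. KN(SiMe3)2 and 18-crown-6 in THF at −78 °C followed by acetaldehyde (Still–Gennari olefination) should then give the Z-configured 2-methylbut-2-enoate 41.

Further compounds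

F1 | step 14 | spiro-epoxide of 22 at C10/C20 (both C10 epimers) | C1OC12CCC(=O)/C(C)=C/CC[C@H](O[Si](C)(C)C(C)(C)C)[C@H]2CCC3(C)OCCO3
F2 | step 14 | C20-hydroxy analogue of 23 | CC(C)(C)[Si](C)(C)O[C@H]1CC[C@H]2[C@@](CO)(CCC(=O)[C@@H]2C)[C@@H]1CCC3(C)OCCO3
F3 | step 14 | O-phenyl thionocarbonate of F2 | CC(C)(C)[Si](C)(C)O[C@H]1CC[C@H]2[C@@](COC(=S)Oc4ccccc4)(CCC(=O)[C@@H]2C)[C@@H]1CCC3(C)OCCO3
F4 | step 12 | divinyl carbinol from 14 and acrolein (both C3 epimers) | CON(C)C(=O)[C@H](CCC1(C)OCCO1)[C@@H](O[Si](C)(C)C(C)(C)C)CC/C=C(\C)C(O)C=C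
F5 | step 12 | triethylsilyl ether of F4 | CON(C)C(=O)[C@H](CCC1(C)OCCO1)[C@@H](O[Si](C)(C)C(C)(C)C)CC/C=C(\C)C(O[Si](CC)(CC)CC)C=C
F6 | step 12 | vinyl ketone | C=CC(=O)[C@H](CCC1(C)OCCO1)[C@@H](O[Si](C)(C)C(C)(C)C)CC/C=C(\C)C(O[Si](CC)(CC)CC)C=C
F7 | step 12 | ten-membered C10 enone from metathesis (C1=C2 geometry immaterial) | O=C1C=CC(O[Si](CC)(CC)CC)/C(C)=C/CC[C@H](O[Si](C)(C)C(C)(C)C)[C@H]1CCC2(C)OCCO2
F8 | step 12 | saturated ten-membered C10 ketone | O=C1CCC(O[Si](CC)(CC)CC)/C(C)=C/CC[C@H](O[Si](C)(C)C(C)(C)C)[C@H]1CCC2(C)OCCO2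
F9 | step 12 | C10 methylene compound (C3 triethylsilyl ether of 21) | C=C1CCC(O[Si](CC)(CC)CC)/C(C)=C/CC[C@H](O[Si](C)(C)C(C)(C)C)[C@H]1CCC2(C)OCCO2
F10 | step 25 | C3 2-[bis(2,2,2-trifluoroethoxy)phosphoryl]propanoate of 38 | C=C1CC[C@H]2[C@@](C)(CC[C@@H](OC(=O)C(C)P(=O)(OCC(F)(F)F)OCC(F)(F)F)[C@]2(C)CO[Si](C)(C)C(C)(C)C)[C@@H]1CC/C(C)=C/C(=O)OCC=C
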